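Late in the runs, at 3.00 min, Friday's flask has made 3.7% of product and Monday's 24.5%, each in percent of its own charge.

all flasks: free catalyst 2 mol%; impurity 69 µM

|  | starting material | reagent | remark |
|---|---|---|---|
| Friday's | 9 mM | 1.2 equiv | run made earlier |
| Monday's | 36 mM | 1.2 equiv | run made earlier |
| flask | 18 mM | 1.20 equiv |  |

- Friday's (time / min: product / %, starting material / %): 0.250: 0.8, 99.0; 0.333: 1.9, 99.0; 0.500: 0, 97.9; 0.833: 0, 96.5; 1.33: 0, 94.0; 2.00: 1.3, 93.1; 3.00: 3.7, 92.6
- Monday's (time / min: product / %, starting material / %): 0.250: 0, 95.8; 0.333: 0.8, 93.3; 0.500: 1.1, 90.8; 0.833: 3.0, 89.1; 1.33: 7.6, 85.3; 2.00: 15.7, 79.4; 3.00: 24.5, 72.2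

(standard deviation of a reading: 1 percentage point)

- factor on the rate of making product when 10% of the starting material are converted if reagent is charged twice over
- factor on the rate when 10% of the starting material are converted if free catalyst is charged at 10 mol% instead

- what was read earlier has a scatter of 1 percentage point, one standard deviation

In concentration, that late product differs by a factor of about 26.5. This is a reading, and a loose one, because Friday's figure stands close to the scatter. Monday's charges of starting material and catalyst are each 4.00 times Friday's, so a rate first order in each gives 16.0, less than the reading.

But the impurity is the same 69 µM in both runs. Suppose it takes catalyst one for one, and call what remains of the charged catalyst the working catalyst. Friday's run then has 111 µM and Monday's 651 µM, which with the factor for starting material gives 23.5, near the reading.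

Our flask's charge leaves 291 µM of working catalyst, so we reckon 19.2% of its catalyst lost. With 10 mol% in this flask, 1730 µM remain, so we expect the rate to rise by 5.95. Reagent stood at 1.2 equiv in both runs, so the runs do not part it from starting material, and our own reckoning gives no number for it.

The forecast gives 1.4 for reagent and 5.9 for catalyst, noting that “reagent and starting material cannot be separated”.

The flask gives 1.40 for doubled reagent and 4.73 for the catalyst.

    starting material + free catalyst ⇌ free catalyst + open intermediate (K = 0.950, k = 360 L mol⁻¹ min⁻¹)
    free catalyst + open intermediate ⇌ catalyst intermediate (K = 4300 L mol⁻¹, k = 7400 L mol⁻¹ min⁻¹)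
    reagent + catalyst intermediate → free catalyst + product (k = 220 L mol⁻¹ min⁻¹)
    free catalyst + impurity → spent catalyst (k = 4.20 × 10⁵ L mol⁻¹ min⁻¹)

When 10% of the starting material is converted, at 1.63 min, spent catalyst holds 19.2% of the catalyst charged in this flask. Divided by the factor in working catalyst, the rate per working catalyst at 10 mol% comes to 0.795 of that at 2 mol%.

Readings and results were computed for an exercise; the scatter is artificial.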